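**Plan**

- Retrosynthesis (guaiane numbering): remove the C8 angelate and the C6 acetate, then cut the seven-membered ring B at C8–C9 and C6–C7 in one stroke. This gives a C7–C8 enol ether of isovaleraldehyde (11) and cyclopentane aldehyde 6 (ring A carrying the C6 formyl and the C1 isopropenyl group). 6 is traced through cyclopentene 3 to (S)-limonene oxide by opening the six-membered ring at the oxirane C–C bond.
- Forward: cleavage of the limonene ring and aldol re-closure give ring A (3); epoxidation and reductive oxirane opening install C4–OH and C5–H; a BF3-mediated aldol–Prins (5+2) annulation of 6 with 11 closes ring B; acetylation, deallylation/desilylation and angeloylation finish.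
- Stereochemistry: the limonene stereocentre (C1) steers the oxirane and hence C4 and C5; C4/C5 control C6, the (E) geometry of 11 sets C7, and the ring closure sets C8; C1 is erased when the C1=C10 alkene forms.
- Enabling feature: on ring A the formyl carbon C6 (on C5) and the CH2 terminus C9 of the C1 isopropenyl group are cis and five atoms apart (C6–C5–C1–C10–C9), so a two-carbon unit bridges them to a seven-membered ring. The tertiary C1–H lies syn to O6, so the C10 cation can shed it to place the tetrasubstituted C1=C10 alkene.

Key step: step 8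

Remark 1: guaiane numbering is used for atoms throughout, also for the monocyclic precursors (C1/C5 ring fusion, C4 methyl carbinol, C6 acetoxy carbon, C7 isopropyl carbon, C8 angeloyloxy carbon, C9 CH2, C10 methyl-bearing alkene carbon).
Remark 2: (−)-limonene oxide (4S, cis/trans mixture at the oxirane) is assumed to be purchased; both oxirane isomers converge on 2, and the material is otherwise one peracid epoxidation away from (S)-(−)-limonene.

**Route**

Step 1
Reactants: 1 (4S)-limonene 1,2-oxide (cis/trans mixture)
Product: 2 (3S)-6-oxo-3-(prop-1-en-2-yl)heptanal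
Conditions: H5IO6, THF/H2O, 0 °C to rt
Reagents that add atoms: water, O
Why: Periodic acid hydrolyses the oxirane and cleaves the resulting 1,2-diol (glycol cleavage), so both oxirane isomers should give the same keto aldehyde while the isopropenyl-bearing stereocentre is untouched.

Step 2
Reactants: 2 (3S)-6-oxo-3-(prop-1-en-2-yl)heptanal
Product: 3 (5R)-2-methyl-5-(prop-1-en-2-yl)cyclopent-1-ene-1-carbaldehyde
Conditions: piperidine (cat.), AcOH (cat.), benzene, reflux, Dean–Stark
Reagents that add atoms: none
Why: The enamine of the aldehyde should add to the methyl ketone and the aldol dehydrate (intramolecular aldol condensation, 5-exo closure), a ring contraction of the limonene skeleton that leaves the C1 stereocentre untouched.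

Step 3
Reactants: 3 (5R)-2-methyl-5-(prop-1-en-2-yl)cyclopent-1-ene-1-carbaldehyde
Product: 4 (1R,2R,5S)-5-methyl-2-(prop-1-en-2-yl)-6-oxabicyclo[3.1.0]hexane-1-carbaldehyde
Conditions: 30% H2O2, NaOH, MeOH, 0 °C
Reagents that add atoms: hydrogen peroxide, OO
Why: Weitz–Scheffer nucleophilic epoxidation should touch only the enal (the isopropenyl group is not electrophilic), and the oxirane should close at C5 on the face anti to the neighbouring isopropenyl group, which fixes the C4–O configuration.

Step 4
Reactants: 4 (1R,2R,5S)-5-methyl-2-(prop-1-en-2-yl)-6-oxabicyclo[3.1.0]hexane-1-carbaldehyde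
Product: 5 (1S,2S,5S)-2-hydroxy-2-methyl-5-(prop-1-en-2-yl)cyclopentane-1-carbaldehyde
Conditions: SmI2 (2.2 equiv), THF/MeOH, −90 °C; pH 7 buffer; used crude
Reagents that add atoms: none
Why: SmI2 reductive cleavage of the C5–O bond of the α,β-epoxy carbonyl unit should give a samarium enolate that is protonated at C5 on the face opposite the flanking methyl and isopropenyl groups (the face of the C4–O–Sm group), setting H5 cis to the C4 hydroxyl, while the cold neutral conditions should spare the aldol from dehydration and retro-aldol cleavage.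

Step 5
Reactants: 5 (1S,2S,5S)-2-hydroxy-2-methyl-5-(prop-1-en-2-yl)cyclopentane-1-carbaldehyde
Product: 6 (1S,2S,5S)-2-methyl-5-(prop-1-en-2-yl)-2-(triethylsilyloxy)cyclopentane-1-carbaldehyde
Conditions: TESOTf, 2,6-lutidine, CH2Cl2, −78 °C
Reagents that add atoms: triethylsilyl trifluoromethanesulfonate, CC[Si](CC)(CC)OS(=O)(=O)C(F)(F)F
Why: Silyl triflate silylation of the tertiary alcohol at low temperature should not epimerise C5, blocks retro-aldol cleavage and keeps O4 from adding to the oxocarbenium ion of step 8.

Step 6
Reactants: 7 3-methylbut-1-yne, 8 pinacolborane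
Product: 9 (E)-4,4,5,5-tetramethyl-2-(3-methylbut-1-en-1-yl)-1,3,2-dioxaborolane
Conditions: Cp2Zr(H)Cl (5 mol%), Et3N (10 mol%), neat, sealed tube, 40 °C
Reagents that add atoms: none
Why: Zirconium-catalysed syn hydroboration of a terminal alkyne should place boron at the terminus and give the (E)-alkenylboronate only.

Step 7
Reactants: 9 (E)-4,4,5,5-tetramethyl-2-(3-methylbut-1-en-1-yl)-1,3,2-dioxaborolane, 10 allyl alcohol
Product: 11 (E)-3-methyl-1-(prop-2-en-1-yloxy)but-1-ene
Conditions: Cu(OAc)2 (2 equiv), Et3N, allyl alcohol as solvent, air, rt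
Reagents that add atoms: none
Why: Chan–Lam-type copper-promoted C–O coupling of alkenyl pinacol boronates with alcohols proceeds with retention of alkene geometry and should give the (E)-enol ether, which is kept below 40 °C to avoid Claisen rearrangement.

Step 8
Reactants: 6 (1S,2S,5S)-2-methyl-5-(prop-1-en-2-yl)-2-(triethylsilyloxy)cyclopentane-1-carbaldehyde, 11 (E)-3-methyl-1-(prop-2-en-1-yloxy)but-1-ene
Product: 13 (4S,5R,6R,7S,8S)-8-(allyloxy)-4-(triethylsilyloxy)guai-1(10)-en-6-ol, via oxocarbenium aldolate 12 (not isolated)
Conditions: 6 and 11 (1.2 equiv), 2,6-di-tert-butyl-4-methylpyridine (0.3 equiv), CH2Cl2, −78 °C; BF3·OEt2 (1.2 equiv) added last, then −40 °C; Et3N, aq NaHCO3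
Reagents that add atoms: none
Why: Proposed new method: BF3-activated aldehyde 6 should be attacked at C6 by the nucleophilic carbon of enol ether 11 (Mukaiyama-type aldol addition) to give oxocarbenium aldolate 12, whose C8 is then captured by the CH2 terminus C9 of the cis isopropenyl group (Prins closure), after which the tertiary C10 cation passes H1 to the syn-axial aldolate oxygen O6 and so places the alkene at C1=C10; the closest known reaction type is the Mukaiyama aldol–Prins cascade of enol ethers with aldehydes, which closes tetrahydropyrans through an alkene tethered on the enol ether oxygen, together with Lewis acid Prins and carbonyl-ene closures of carbocycles onto isopropenyl groups. The seven-membered ring closes 7-endo with respect to the C9=C10 alkene (Markovnikov, exo with respect to the oxocarbenium bond) through a chair-like array in which the cyclopentane is cis-fused. C6 is set by substrate control, the enol ether approaching anti to the quaternary C4 and its OTES group from the side of H1 and H5 while the formyl hydrogen sits between the cis methyl and isopropenyl groups. C7 follows from the (E) geometry of 11 in an open antiperiplanar transition state with the allyloxy group turned towards the formyl hydrogen, which gives the 6,7-anti aldol relation (O6 and isopropyl cis on the ring). C8 is set in the ring closure, where the isopropyl and allyloxy groups are both equatorial and the oxocarbenium C–H points towards O6. The step needs capture of 12 by the internal alkene ahead of a second molecule of 11 and loss of H1 ahead of H9, H14 or ether formation at C10, and these should be secured by the low temperature and small excess of 11, the cis placement of formyl and isopropenyl groups on ring A, and the syn-axial relation of O6 and H1.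

Step 9
Reactants: 13 (4S,5R,6R,7S,8S)-8-(allyloxy)-4-(triethylsilyloxy)guai-1(10)-en-6-ol
Product: 14 (4S,5R,6R,7R,8S)-8-(allyloxy)-4-(triethylsilyloxy)guai-1(10)-en-6-yl acetate
Conditions: Ac2O, DMAP, Et3N, CH2Cl2, rt
Reagents that add atoms: acetic anhydride, CC(=O)OC(C)=O
Why: DMAP-catalysed acylation should acetylate the only free hydroxyl (C6), the other two oxygens being masked as allyl and silyl ethers.

Step 10
Reactants: 14 (4S,5R,6R,7R,8S)-8-(allyloxy)-4-(triethylsilyloxy)guai-1(10)-en-6-yl acetate
Product: 16 (4S,5R,6R,7R,8S)-4,8-dihydroxyguai-1(10)-en-6-yl acetate, via prop-1-enyl ether 15 (not isolated)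
Conditions: [Ir(cod)(PMePh2)2]PF6 (3 mol%, H2-activated), THF, rt; then 1 M HCl, THF/H2O, 0 °C to rt
Reagents that add atoms: none
Why: Iridium-catalysed isomerisation of the allyl ether to the (E)-prop-1-enyl ether followed by mild aqueous acid should hydrolyse the enol ether and the tertiary TES ether together, while the acetate and the tetrasubstituted alkene are inert.

Step 11
Reactants: 16 (4S,5R,6R,7R,8S)-4,8-dihydroxyguai-1(10)-en-6-yl acetate, 17 angelic acid
Product: 19 (4S,5R,6R,7R,8S)-6-acetoxy-4-hydroxyguai-1(10)-en-8-yl (Z)-2-methylbut-2-enoate, via mixed anhydride 18 (not isolated)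
Conditions: 17, 2,4,6-Cl3C6H2COCl, Et3N, toluene, rt; then 16, toluene, 80 °C
Reagents that add atoms: none
Why: Yamaguchi-type mixed anhydride acylation without DMAP is the protocol that keeps the (Z) geometry of angelates, and only the secondary C8 hydroxyl should react because the tertiary C4 hydroxyl is too hindered.

**Compound list**

1 | (4S)-limonene 1,2-oxide, (4S)-1-methyl-4-(prop-1-en-2-yl)-7-oxabicyclo[4.1.0]heptane, cis/trans mixture at the oxirane | CC12OC1C[C@H](CC2)C(C)=C | starting material
2 | (3S)-6-oxo-3-(prop-1-en-2-yl)heptanal | O=CC[C@H](CCC(C)=O)C(C)=C | intermediate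
3 | (5R)-2-methyl-5-(prop-1-en-2-yl)cyclopent-1-ene-1-carbaldehyde | CC(=C)[C@H]1CCC(C)=C1C=O | intermediate
4 | (1R,2R,5S)-5-methyl-2-(prop-1-en-2-yl)-6-oxabicyclo[3.1.0]hexane-1-carbaldehyde (oxirane trans to isopropenyl) | CC(=C)[C@H]1CC[C@]2(C)O[C@]12C=O | intermediate
5 | (1S,2S,5S)-2-hydroxy-2-methyl-5-(prop-1-en-2-yl)cyclopentane-1-carbaldehyde (CHO, 2-methyl and isopropenyl all cis, OH trans to CHO) | CC(=C)[C@H]1CC[C@](C)(O)[C@H]1C=O | intermediate
6 | (1S,2S,5S)-2-methyl-5-(prop-1-en-2-yl)-2-(triethylsilyloxy)cyclopentane-1-carbaldehyde | CC(=C)[C@H]1CC[C@](C)(O[Si](CC)(CC)CC)[C@H]1C=O | intermediate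
7 | 3-methylbut-1-yne | CC(C)C#C | starting material
8 | pinacolborane (4,4,5,5-tetramethyl-1,3,2-dioxaborolane) | CC1(C)OBOC1(C)C | starting material
9 | (E)-4,4,5,5-tetramethyl-2-(3-methylbut-1-en-1-yl)-1,3,2-dioxaborolane | CC(C)/C=C/B1OC(C)(C)C(C)(C)O1 | intermediate
10 | allyl alcohol (prop-2-en-1-ol) | C=CCO | starting material
11 | (E)-3-methyl-1-(prop-2-en-1-yloxy)but-1-ene | CC(C)/C=C/OCC=C | intermediate
12 | BF3-bound oxocarbenium aldolate: 6-O-trifluoroborate, 8-O-allyl oxocarbenium ion on the open C6–C7–C8 chain, (6S,7S) | CC(=C)[C@H]1CC[C@](C)(O[Si](CC)(CC)CC)[C@H]1[C@H](O[B-](F)(F)F)[C@H](C(C)C)C=[O+]CC=C | intermediate (not isolated)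
13 | (4S,5R,6R,7S,8S)-8-(allyloxy)-4-(triethylsilyloxy)guai-1(10)-en-6-ol | C=CCO[C@H]1CC(C)=C2CC[C@](C)(O[Si](CC)(CC)CC)[C@H]2[C@H](O)[C@@H]1C(C)C | intermediate
14 | (4S,5R,6R,7R,8S)-8-(allyloxy)-4-(triethylsilyloxy)guai-1(10)-en-6-yl acetate | C=CCO[C@H]1CC(C)=C2CC[C@](C)(O[Si](CC)(CC)CC)[C@H]2[C@H](OC(C)=O)[C@@H]1C(C)C | intermediate
15 | (4S,5R,6R,7R,8S)-8-[(E)-prop-1-en-1-yloxy]-4-(triethylsilyloxy)guai-1(10)-en-6-yl acetate | C/C=C/O[C@H]1CC(C)=C2CC[C@](C)(O[Si](CC)(CC)CC)[C@H]2[C@H](OC(C)=O)[C@@H]1C(C)C | intermediate (not isolated)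
16 | (4S,5R,6R,7R,8S)-4,8-dihydroxyguai-1(10)-en-6-yl acetate | O[C@H]1CC(C)=C2CC[C@](C)(O)[C@H]2[C@H](OC(C)=O)[C@@H]1C(C)C | intermediate
17 | angelic acid, (Z)-2-methylbut-2-enoic acid | C/C=C(/C)C(=O)O | starting material
18 | (Z)-2-methylbut-2-enoic 2,4,6-trichlorobenzoic anhydride | C/C=C(/C)C(=O)OC(=O)c1c(Cl)cc(Cl)cc1Cl | intermediate (not isolated)
19 | (4S,5R,6R,7R,8S)-6-acetoxy-4-hydroxyguai-1(10)-en-8-yl (Z)-2-methylbut-2-enoate | C/C=C(/C)C(=O)O[C@H]1CC(C)=C2CC[C@](C)(O)[C@H]2[C@H](OC(C)=O)[C@@H]1C(C)C | target

**Step count**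

Total steps: 11. Longest linear sequence: 9 steps (steps 1 to 5 and 8 to 11); steps 6 and 7 form the side branch to 11.

**Steps most likely to fail**

1. Step 8 (proposed new method). Several things may go wrong here:
   - the oxocarbenium ion may be intercepted by a second molecule of enol ether or by O6 instead of the internal alkene;
   - 6 may close onto its own isopropenyl group before 11 adds;
   - the facial or anti selectivity of the aldol event may be poor;
   - proton loss from the C10 cation may be unselective.

   The fallback separates the two bond formations with known chemistry and sets out from 6. L-Proline-catalysed direct cross-aldol reaction with isovaleraldehyde (DMF, 4 °C, slow addition of the donor) should give, under catalyst control, the anti aldol, the C6-hydroxy C8-aldehyde F1. Acetal formation with allyl alcohol (PPTS, molecular sieves, rt) gives the diallyl acetal F2. SnCl4 or BF3·OEt2 in CH2Cl2 at −78 °C then ionises the acetal, and an acetal-initiated alkene (Prins) cyclisation closes ring B; the route is rejoined at 13.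

2. Step 4. The aldehyde may be over-reduced, the samarium enolate may be protonated from the wrong face, or the β-hydroxy aldehyde may epimerise or dehydrate on isolation. The fallback moves the C–O cleavage to the ester oxidation level, where both the reaction and the product are more robust, and sets out from 4. Pinnick oxidation (NaClO2, NaH2PO4, 2-methylbut-2-ene) gives the epoxy acid F3, and TMSCHN2 gives the methyl glycidate F4. SmI2 with HMPA and N,N-dimethylethanolamine in THF opens the oxirane to the β-hydroxy ester F5. TESOTf/2,6-lutidine gives the silyl ether ester F6, and i-Bu2AlH in CH2Cl2 at −78 °C reduces it to the aldehyde; the route is rejoined at 6.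

3. Step 11. The angelate may isomerise to the tiglate at 80 °C, or acylation of the hindered C8 hydroxyl may stall. The fallback builds the (Z)-alkene on the substrate and sets out from 16. Esterification with 2-[bis(2,2,2-trifluoroethoxy)phosphoryl]propanoic acid (DCC, DMAP, CH2Cl2) gives the C8 phosphonopropanoate F7. Still–Gennari olefination with acetaldehyde (KN(SiMe3)2, 18-crown-6, THF, −78 °C) then forms the (Z)-2-methylbut-2-enoate and arrives at 19.

**Further compounds**

F1 | step 8 | anti aldol of 6 with isovaleraldehyde: (6S,7S) C6-hydroxy C7-isopropyl C8-aldehyde, cyclopentane unit as in 6 | CC(=C)[C@H]1CC[C@](C)(O[Si](CC)(CC)CC)[C@H]1[C@H](O)[C@H](C(C)C)C=O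
F2 | step 8 | diallyl acetal of F1 | CC(=C)[C@H]1CC[C@](C)(O[Si](CC)(CC)CC)[C@H]1[C@H](O)[C@H](C(C)C)C(OCC=C)OCC=C
F3 | step 4 | (1R,2R,5S)-5-methyl-2-(prop-1-en-2-yl)-6-oxabicyclo[3.1.0]hexane-1-carboxylic acid | CC(=C)[C@H]1CC[C@]2(C)O[C@]12C(=O)O
F4 | step 4 | methyl ester of F3 | CC(=C)[C@H]1CC[C@]2(C)O[C@]12C(=O)OC
F5 | step 4 | methyl 2-hydroxy-2-methyl-5-(prop-1-en-2-yl)cyclopentane-1-carboxylate, relative and absolute configuration as in 5 | CC(=C)[C@H]1CC[C@](C)(O)[C@H]1C(=O)OC
F6 | step 4 | triethylsilyl ether of F5 | CC(=C)[C@H]1CC[C@](C)(O[Si](CC)(CC)CC)[C@H]1C(=O)OC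
F7 | step 11 | 8-O-{2-[bis(2,2,2-trifluoroethoxy)phosphoryl]propanoyl} derivative of 16 | CC(C(=O)O[C@H]1CC(C)=C2CC[C@](C)(O)[C@H]2[C@H](OC(C)=O)[C@@H]1C(C)C)P(=O)(OCC(F)(F)F)OCC(F)(F)F
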